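**Plan**

- Retrosynthesis: the first cut is the ring D O–CH bond between the ring C carboxyl oxygen and the lactol carbon. Then come the ester C–O bond of the central seven-membered ring B, the diaryl ether C–O bond on ring A, and the formyl C–C bond on ring C.
- Forward: ring C (five steps from 2,4-dihydroxy-3-methylbenzoic acid) and ring A (three steps from 2,6-difluoro-4-methylbenzaldehyde) are joined by SNAr. Ring B is closed by lactonisation and ring D is closed last.
- Enabling feature: the only stereocentre is the lactol carbon of ring D, an acyl acetal carbon on ring C next to the carboxyl carbon. As a diallyl acetal it is prochiral (two enantiotopic allyloxy groups), and as an O-allyl ether it cannot epimerise by ring–chain tautomerism.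
- Stereochemistry: a chiral Brønsted acid ionises one allyloxy group and the neighbouring carboxylic acid closes ring D enantioselectively (R). The lactol allyl ether and the ring A allyl ether are removed together at the end, on the allyl side, under neutral conditions.

Key step: step 17

Assumption: the sense of induction of the chiral acid cannot be predicted, so the (R)-catalyst is written and its mirror image is to be used if the first run should give the S acetal carbon.
Remark: the ring A hydroxymethyl group is carried as an allyl ether instead of a silyl ether, so that one final operation frees it together with the lactol. A palladium-mediated removal of the lactol allyl group is avoided because the lactol anion would open to the achiral formyl carboxylate.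
Remark: the free lactol of 25 can racemise through its open formyl acid in basic or strongly protic media, so it is to be isolated cold and kept as a solid.

**Route**

Step 1
Reactants: 1 2,4-dihydroxy-3-methylbenzoic acid
Product: 2 allyl 2,4-dihydroxy-3-methylbenzoate
Conditions: allyl bromide, KHCO3, DMF, 40 °C
Reagents that add atoms: allyl bromide, C=CCBr
Why: Carboxylate O-alkylation: hydrogencarbonate deprotonates only the carboxylic acid, so the ester should form while both phenols stay free.

Step 2
Reactants: 2 allyl 2,4-dihydroxy-3-methylbenzoate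
Product: 3 allyl 5-formyl-2,4-dihydroxy-3-methylbenzoate
Conditions: MgCl2, Et3N, (CH2O)n, MeCN, reflux; 1 M HCl work-up
Reagents that add atoms: paraformaldehyde (as formaldehyde), C=O
Why: Magnesium phenoxide-directed ortho-formylation (Casnati–Skattebøl); C5 is the only free position ortho to a phenolic oxygen, so one regioisomer is expected.

Step 3
Reactants: 3 allyl 5-formyl-2,4-dihydroxy-3-methylbenzoate
Product: 4 allyl 5-formyl-2,4-bis(4-methoxybenzyloxy)-3-methylbenzoate
Conditions: 4-MeOC6H4CH2Cl (2.5 equiv), K2CO3, Bu4NI (cat.), DMF, 60 °C
Reagents that add atoms: 4-methoxybenzyl chloride, COc1ccc(CCl)cc1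
Why: Williamson etherification of both hydrogen-bonded phenols under forcing carbonate conditions, giving ethers that can later be removed oxidatively.

Step 4
Reactants: 4 allyl 5-formyl-2,4-bis(4-methoxybenzyloxy)-3-methylbenzoate
Product: 6 allyl 5-hydroxy-2,4-bis(4-methoxybenzyloxy)-3-methylbenzoate, via aryl formate 5 (not isolated)
Conditions: mCPBA, CH2Cl2, 0 °C → rt; then Et3N, MeOH, rt
Reagents that add atoms: 3-chloroperbenzoic acid, O=C(OO)c1cccc(Cl)c1
Why: Baeyer–Villiger (Dakin-type) oxidation in which the aryl group, activated by ortho and para alkoxy groups, migrates to give the formate, which is methanolysed in the same flask; the electron-poor allyl ester alkene should be epoxidised far more slowly.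

Step 5
Reactants: 6 allyl 5-hydroxy-2,4-bis(4-methoxybenzyloxy)-3-methylbenzoate
Product: 7 allyl 5-hydroxy-6-iodo-2,4-bis(4-methoxybenzyloxy)-3-methylbenzoate
Conditions: I2 (1.1 equiv), NaHCO3, THF–H2O, 0 °C → rt
Reagents that add atoms: iodine, II
Why: Electrophilic aromatic iodination of the phenoxide at the only open ring position, ortho to the hydroxyl group (as in the iodination of isovanillin between OH and a carbonyl-bearing carbon); without acid activation the anisole rings of the protecting groups should not react.

Step 6
Reactants: 8 2,6-difluoro-4-methylbenzaldehyde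
Product: 9 2-fluoro-6-methoxy-4-methylbenzaldehyde
Conditions: NaOMe (1.05 equiv), MeOH, 0 °C → rt
Reagents that add atoms: sodium methoxide, C[O-].[Na+]
Why: SNAr of one ortho fluorine activated by the formyl group; the methoxy group introduced deactivates the ring toward a second substitution.

Step 7
Reactants: 9 2-fluoro-6-methoxy-4-methylbenzaldehyde
Product: 10 3-bromo-2-fluoro-6-methoxy-4-methylbenzaldehyde
Conditions: NBS (1.05 equiv), DMF, 0 °C → rt, dark
Reagents that add atoms: N-bromosuccinimide, O=C1CCC(=O)N1Br
Why: Electrophilic aromatic bromination para to the methoxy group (and ortho to fluorine), the position favoured over the one ortho to OMe as in 3-fluoroanisole; a polar solvent and darkness suppress benzylic bromination.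

Step 8
Reactants: 10 3-bromo-2-fluoro-6-methoxy-4-methylbenzaldehyde
Product: 11 2-(trimethylsilyl)ethyl 2-fluoro-3-formyl-4-methoxy-6-methylbenzoate
Conditions: Pd(OAc)2 (2 mol%), Xantphos [4,5-bis(diphenylphosphino)-9,9-dimethylxanthene] (4 mol%), CO (1 atm), Et3N, Me3SiCH2CH2OH (3 equiv), toluene, 90 °C
Reagents that add atoms: carbon monoxide, [C-]#[O+]; 2-(trimethylsilyl)ethanol, C[Si](C)(C)CCO
Why: Palladium-catalysed alkoxycarbonylation of the aryl bromide (Heck carbonylation) at atmospheric CO pressure; with an amine base the aldehyde and the aryl fluoride should be spectators.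

Step 9
Reactants: 7 allyl 5-hydroxy-6-iodo-2,4-bis(4-methoxybenzyloxy)-3-methylbenzoate; 11 2-(trimethylsilyl)ethyl 2-fluoro-3-formyl-4-methoxy-6-methylbenzoate
Product: 12 diaryl ether (ring A: CO2CH2CH2SiMe3, CHO; ring C: I, CO2-allyl, two 4-methoxybenzyl ethers)
Conditions: K2CO3 (1.5 equiv), DMF, 60 °C
Reagents that add atoms: none
Why: SNAr diaryl ether synthesis: the fluorine of 11 lies between an ortho formyl and an ortho ester group, so the hindered phenoxide of 7 should displace it at moderate temperature, while the aryl iodide is inert to SNAr.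

Step 10
Reactants: 12 diaryl ether with ring A aldehyde
Product: 13 diaryl ether with ring A hydroxymethyl group
Conditions: NaBH4, THF–MeOH (4:1), 0 °C
Reagents that add atoms: none
Why: Chemoselective borohydride reduction of the only aldehyde; the two hindered benzoate esters and the aryl iodide should be untouched at 0 °C.

Step 11
Reactants: 13 diaryl ether with ring A hydroxymethyl group
Product: 14 diaryl ether with ring A allyloxymethyl group
Conditions: NaH (1.3 equiv), allyl bromide (3 equiv), Bu4NI (cat.), THF–DMF, 0 °C
Reagents that add atoms: allyl bromide, C=CCBr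
Why: Williamson etherification of the primary benzylic alkoxide with excess allyl bromide, fast enough at 0 °C to outrun attack on the hindered esters.

Step 12
Reactants: 14 diaryl ether with ring A allyloxymethyl group
Product: 16 diaryl ether with ring C aldehyde, via arylmagnesium chloride 15 (not isolated)
Conditions: i-PrMgCl·LiCl (1.1 equiv), THF, −40 °C; then DMF, −40 → 0 °C; aq. NH4Cl
Reagents that add atoms: N,N-dimethylformamide, CN(C)C=O
Why: Iodine–magnesium exchange with the turbo-Grignard reagent (Knochel) should give an ester-chelated arylmagnesium that is stable at −40 °C and is formylated by DMF (Bouveault aldehyde synthesis); the ring A aldehyde is already reduced and protected, so only one aldehyde is present.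

Step 13
Reactants: 16 diaryl ether with ring C aldehyde
Product: 17 diaryl ether diphenol
Conditions: DDQ (2.4 equiv), CH2Cl2–pH 7 phosphate buffer (10:1), 0 °C → rt
Reagents that add atoms: none
Why: Oxidative cleavage of the two aryl 4-methoxybenzyl ethers by DDQ; the ring A benzylic ether sits on an ester-deactivated, di-ortho-substituted arene and should be oxidised much more slowly.

Step 14
Reactants: 17 diaryl ether diphenol
Product: 19 depsidone aldehyde, via seco acid 18 (not isolated)
Conditions: Bu4NF (1.5 equiv), THF, 0 °C → rt; 1 M HCl wash; then DCC (1.5 equiv), DMAP (0.2 equiv), CH2Cl2 (2 mM), rt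
Reagents that add atoms: none
Why: Fluoride-induced β-elimination frees the ring A acid, and Steglich carbodiimide lactonisation at high dilution should close seven-membered ring B onto the phenol next to the ether oxygen, the only one within reach (the other is hydrogen-bonded to the ring C ester).

Step 15
Reactants: 19 depsidone aldehyde
Product: 20 depsidone diallyl acetal
Conditions: CH2=CHCH2OSiMe3 (4 equiv), Me3SiOTf (10 mol%), CH2Cl2, −78 → −30 °C; pyridine, then aq. NaHCO3
Reagents that add atoms: allyloxytrimethylsilane, C=CCO[Si](C)(C)C
Why: Noyori acetalisation with an alkoxysilane under aprotic conditions, which avoids the free hemiacetal that would attack the neighbouring ester and close ring D as a racemate; any aryl silyl ether formed is lost on work-up.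

Step 16
Reactants: 20 depsidone diallyl acetal
Product: 22 depsidone carboxylic acid with adjacent diallyl acetal, via phenylsilyl ester 21 (not isolated)
Conditions: Pd(PPh3)4 (5 mol%), PhSiH3 (2 equiv), CH2Cl2, 0 °C; cold pH 7 buffer; used at once without chromatography
Reagents that add atoms: none
Why: Tsuji–Trost deallylation: zerovalent palladium ionises only the allyl carboxylate (the benzylic and acetal allyl ethers have poor leaving groups), PhSiH3 reduces the π-allyl group to propene, and the silyl ester is hydrolysed cold at neutral pH so that the acid does not close ring D by itself.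

Step 17
Reactants: 22 depsidone carboxylic acid with adjacent diallyl acetal
Product: 23 (R)-O-allyl lactol ether of the ring A allyl-protected target
Conditions: (R)-[3,3'-bis(2,4,6-triisopropylphenyl)-1,1'-binaphthalene-2,2'-diyl] N-(trifluoromethanesulfonyl)phosphoramide (10 mol%), 5 Å molecular sieves, toluene, −60 °C
Reagents that add atoms: none
Why: Proposed new method: the strong chiral acid protonates one of the two enantiotopic allyloxy groups, allyl alcohol leaves, and the aryl oxocarbenium ion, paired with the chiral phosphoramidate anion, is captured by the neighbouring carboxyl oxygen. The closest known reaction types are chiral phosphoric acid-catalysed asymmetric transacetalisation of hydroxy acetals and enantioselective O-functionalisation of 3-hydroxyphthalides; a carboxylic acid as the internal nucleophile is untested. Ring D closes in a 5-exo-trig mode on the oxocarbenium carbon, which forms its O–CH bond. The new stereocentre is set under catalyst control by the chiral counter-anion shielding one face of the planar cation; the substrate has no other stereo-element. The step needs the catalyst-bound ion pair to outrun closure driven by the substrate's own carboxylic acid: the acetal carbon sits on an electron-poor, di-ortho-substituted ring, so self-ionisation should be slow at −60 °C while the far stronger phosphoramide still ionises it, and the sieves take up allyl alcohol. The product is an acyl acetal, much harder to ionise than the dialkyl acetal and unable to ring-open, so its configuration should hold.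

Step 18
Reactants: 23 (R)-O-allyl lactol ether of the ring A allyl-protected target
Product: 25 CNP0367167.1 (R), via bis(prop-1-enyl) ether 24 (not isolated)
Conditions: [Ir(cod)(PMePh2)2]PF6 (5 mol%, activated with H2, then under Ar), THF, rt; then N-iodosuccinimide (2.2 equiv), THF–H2O (10:1), 0 °C
Reagents that add atoms: none
Why: Iridium hydride-catalysed isomerisation turns both allyl ethers into (E)-prop-1-enyl ethers, and iodonium-induced hydrolysis of these enol ethers (as used for anomeric allyl ethers) cleaves on the propenyl side, so the C–O bonds at the acetal carbon are not broken and the neutral lactol is released without passing through its ring-opened anion.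

**Compound list**

1 | 2,4-dihydroxy-3-methylbenzoic acid | Cc1c(O)ccc(C(=O)O)c1O | starting material
2 | allyl 2,4-dihydroxy-3-methylbenzoate | C=CCOC(=O)c1ccc(O)c(C)c1O | intermediate
3 | allyl 5-formyl-2,4-dihydroxy-3-methylbenzoate | C=CCOC(=O)c1cc(C=O)c(O)c(C)c1O | intermediate
4 | allyl 5-formyl-2,4-bis(4-methoxybenzyloxy)-3-methylbenzoate | C=CCOC(=O)c1cc(C=O)c(OCc2ccc(OC)cc2)c(C)c1OCc1ccc(OC)cc1 | intermediate
5 | allyl 5-formyloxy-2,4-bis(4-methoxybenzyloxy)-3-methylbenzoate (aryl formate) | C=CCOC(=O)c1cc(OC=O)c(OCc2ccc(OC)cc2)c(C)c1OCc1ccc(OC)cc1 | intermediate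
6 | allyl 5-hydroxy-2,4-bis(4-methoxybenzyloxy)-3-methylbenzoate | C=CCOC(=O)c1cc(O)c(OCc2ccc(OC)cc2)c(C)c1OCc1ccc(OC)cc1 | intermediate
7 | allyl 5-hydroxy-6-iodo-2,4-bis(4-methoxybenzyloxy)-3-methylbenzoate | C=CCOC(=O)c1c(I)c(O)c(OCc2ccc(OC)cc2)c(C)c1OCc1ccc(OC)cc1 | intermediate
8 | 2,6-difluoro-4-methylbenzaldehyde | Cc1cc(F)c(C=O)c(F)c1 | starting material
9 | 2-fluoro-6-methoxy-4-methylbenzaldehyde | COc1cc(C)cc(F)c1C=O | intermediate
10 | 3-bromo-2-fluoro-6-methoxy-4-methylbenzaldehyde | COc1cc(C)c(Br)c(F)c1C=O | intermediate
11 | 2-(trimethylsilyl)ethyl 2-fluoro-3-formyl-4-methoxy-6-methylbenzoate | COc1cc(C)c(C(=O)OCC[Si](C)(C)C)c(F)c1C=O | intermediate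
12 | 2-(trimethylsilyl)ethyl 2-[3-(allyloxycarbonyl)-2-iodo-4,6-bis(4-methoxybenzyloxy)-5-methylphenoxy]-3-formyl-4-methoxy-6-methylbenzoate | COc1cc(C)c(C(=O)OCC[Si](C)(C)C)c(Oc2c(I)c(C(=O)OCC=C)c(OCc3ccc(OC)cc3)c(C)c2OCc2ccc(OC)cc2)c1C=O | intermediate
13 | the 3-(hydroxymethyl) analogue of 12 (ring A CH2OH in place of CHO) | COc1cc(C)c(C(=O)OCC[Si](C)(C)C)c(Oc2c(I)c(C(=O)OCC=C)c(OCc3ccc(OC)cc3)c(C)c2OCc2ccc(OC)cc2)c1CO | intermediate
14 | the 3-(allyloxymethyl) analogue of 12 (ring A CH2O-allyl) | COc1cc(C)c(C(=O)OCC[Si](C)(C)C)c(Oc2c(I)c(C(=O)OCC=C)c(OCc3ccc(OC)cc3)c(C)c2OCc2ccc(OC)cc2)c1COCC=C | intermediate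
15 | arylmagnesium chloride from 14 (MgCl in place of I on ring C) | COc1cc(C)c(C(=O)OCC[Si](C)(C)C)c(Oc2c([Mg]Cl)c(C(=O)OCC=C)c(OCc3ccc(OC)cc3)c(C)c2OCc2ccc(OC)cc2)c1COCC=C | intermediate
16 | 2-(trimethylsilyl)ethyl 2-[3-(allyloxycarbonyl)-2-formyl-4,6-bis(4-methoxybenzyloxy)-5-methylphenoxy]-3-(allyloxymethyl)-4-methoxy-6-methylbenzoate | COc1cc(C)c(C(=O)OCC[Si](C)(C)C)c(Oc2c(C=O)c(C(=O)OCC=C)c(OCc3ccc(OC)cc3)c(C)c2OCc2ccc(OC)cc2)c1COCC=C | intermediate
17 | 2-(trimethylsilyl)ethyl 2-[3-(allyloxycarbonyl)-2-formyl-4,6-dihydroxy-5-methylphenoxy]-3-(allyloxymethyl)-4-methoxy-6-methylbenzoate | COc1cc(C)c(C(=O)OCC[Si](C)(C)C)c(Oc2c(C=O)c(C(=O)OCC=C)c(O)c(C)c2O)c1COCC=C | intermediate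
18 | 2-[3-(allyloxycarbonyl)-2-formyl-4,6-dihydroxy-5-methylphenoxy]-3-(allyloxymethyl)-4-methoxy-6-methylbenzoic acid (seco acid) | COc1cc(C)c(C(=O)O)c(Oc2c(C=O)c(C(=O)OCC=C)c(O)c(C)c2O)c1COCC=C | intermediate
19 | depsidone aldehyde: ring A with OMe, Me, CH2O-allyl; ring C, going round from the ether carbon, with CHO, CO2-allyl, OH, Me | COc1cc(C)c2c(c1COCC=C)Oc1c(C=O)c(C(=O)OCC=C)c(O)c(C)c1OC2=O | intermediate
20 | depsidone diallyl acetal: as 19 with CH(O-allyl)2 in place of CHO | COc1cc(C)c2c(c1COCC=C)Oc1c(C(OCC=C)OCC=C)c(C(=O)OCC=C)c(O)c(C)c1OC2=O | intermediate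
21 | phenylsilyl ester of 22 | COc1cc(C)c2c(c1COCC=C)Oc1c(C(OCC=C)OCC=C)c(C(=O)O[SiH2]c3ccccc3)c(O)c(C)c1OC2=O | intermediate
22 | depsidone carboxylic acid with adjacent diallyl acetal (ring A CH2O-allyl, ring C free OH) | COc1cc(C)c2c(c1COCC=C)Oc1c(C(OCC=C)OCC=C)c(C(=O)O)c(O)c(C)c1OC2=O | intermediate
23 | (R)-O-allyl lactol ether: ring D closed, lactol carbon R, ring A CH2O-allyl | COc1cc(C)c2c(c1COCC=C)Oc1c(c(C)c(O)c3c1[C@H](OCC=C)OC3=O)OC2=O | intermediate
24 | bis[(E)-prop-1-enyl] ether of the target (lactol carbon R) | COc1cc(C)c2c(c1CO/C=C/C)Oc1c(c(C)c(O)c3c1[C@H](O/C=C/C)OC3=O)OC2=O | intermediate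
25 | CNP0367167.1, lactol carbon R | COc1cc(C)c2c(c1CO)Oc1c(c(C)c(O)c3c1[C@H](O)OC3=O)OC2=O | target

**Step count**

Total: 18 steps. Longest linear sequence: 15 steps (steps 1–5, then 9–18).

**Steps most likely to fail**

Step 17 (the proposed new method). The ring closure may be driven by the substrate's own carboxylic acid before the chiral ion pair forms, or the ion pair may discriminate the two faces poorly; either lowers the enantiomeric purity. The fallback uses known chemistry and sets out from 22. The acid is closed with an achiral acid (pyridinium p-toluenesulfonate, CH2Cl2, 0 °C, ordinary pseudo-ester formation) to the racemic O-allyl lactol ether F1. Its enantiomers are separated by preparative chromatography on a chiral stationary phase, and the R enantiomer is 23, where the route is rejoined.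

Step 9. Crowding around the new tetra-ortho-substituted ether may slow the substitution, so that the activated fluoride is lost to side reactions at the higher temperature then needed. The fallback sets out from 6 and 11 and comes back at 16. The un-iodinated phenol 6, which has one free ortho position, is coupled with 11 under the same SNAr conditions to the iodine-free diaryl ether F2. NaBH4 reduction gives the benzylic alcohol F3, and allylation (NaH, allyl bromide) gives the allyl ether F4. The ring C formyl group is then introduced by directed ortho-magnesiation with (2,2,6,6-tetramethylpiperidin-1-yl)MgCl·LiCl at the only ring C hydrogen, between the ester and the aryloxy group, followed by a DMF quench to give 16.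

Step 13. DDQ may also abstract hydride from the ring A benzylic ether, or oxidise the freed 4-aryloxyphenol further. The fallback sets out from 16 and comes back at 17. The two 4-methoxybenzyl groups are removed without an oxidant, by Lewis acid-assisted nucleophilic dealkylation with MgBr2·OEt2 and Me2S in CH2Cl2. No new compound arises on the way (F0).

Further compounds
F1 | step 17 | racemic O-allyl lactol ether (racemate of 23) | COc1cc(C)c2c(c1COCC=C)Oc1c(c(C)c(O)c3c1C(OCC=C)OC3=O)OC2=O
F2 | step 9 | 2-(trimethylsilyl)ethyl 2-[5-(allyloxycarbonyl)-2,4-bis(4-methoxybenzyloxy)-3-methylphenoxy]-3-formyl-4-methoxy-6-methylbenzoate (iodine-free diaryl ether) | COc1cc(C)c(C(=O)OCC[Si](C)(C)C)c(Oc2cc(C(=O)OCC=C)c(OCc3ccc(OC)cc3)c(C)c2OCc2ccc(OC)cc2)c1C=O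
F3 | step 9 | the 3-(hydroxymethyl) analogue of F2 (benzylic alcohol) | COc1cc(C)c(C(=O)OCC[Si](C)(C)C)c(Oc2cc(C(=O)OCC=C)c(OCc3ccc(OC)cc3)c(C)c2OCc2ccc(OC)cc2)c1CO
F4 | step 9 | the 3-(allyloxymethyl) analogue of F2 (allyl ether) | COc1cc(C)c(C(=O)OCC[Si](C)(C)C)c(Oc2cc(C(=O)OCC=C)c(OCc3ccc(OC)cc3)c(C)c2OCc2ccc(OC)cc2)c1COCC=C
F0 | step 13 | none | none
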